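**Plan**

1. Numbering: ring as cyclohex-2-en-1-one (C1 = C=O, C2H=, C3–CH3, C4 quaternary, C5H–CH3, C6H2), chain from C7 (the CH2 on C4). The retrosynthesis cuts C8–C9 (sp3–sp2 Negishi coupling) into ring iodide 13 and dienyl iodide 27, then C1–C2 and C3–C4 of the ring, and last C1–C6 and C4–C5 of a cyclobutenone.
2. Enabling feature: C2H=C3(CH3) and C6H2–C5H(CH3) are the same propyne-derived unit on either side of the fully substituted C4, para to the C1 carbonyl. The cyclohexenone is thus one reduced arm of the Cs-symmetric cyclohexa-2,5-dienone 10, and C4 (no hydrogen) keeps that dienone from becoming a phenol.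
3. Rings, forward: amide 3 → four-membered ring 7 (keteniminium + propyne) → six-membered ring 9 by Ni(0)-catalysed insertion of a second propyne unit into the acyl–C4 bond → 10 → 12.
4. Chain, forward: carboalumination/oxirane opening gives the 3E alkene, Negishi coupling with 4-bromofuranone the butenolide, hydrozirconation–iodination the 7E alkenyl iodide; a final Negishi coupling joins ring and chain.
5. Stereochemistry: C4 and C5 are both set in step 5 by Cu–H desymmetrisation of 10 (arm chosen by the chiral ligand, face by the C4 substituents). Both trisubstituted alkenes come from syn carbo- or hydrometalation of alkynes.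

Key step: step 3

Assumption: the sense of induction of the chiral Cu–H catalyst on 10 cannot be predicted with certainty; the ligand enantiomer that leads to (4R,5R)-12 is to be fixed by a test reaction.

**Route**

Step 1
Reactants: 1 1-(pyrrolidin-1-yl)propan-1-one; 2 1-bromo-2-chloroethane
Product: 3 4-chloro-2-methyl-1-(pyrrolidin-1-yl)butan-1-one (racemic)
Conditions: LDA (1.0 equiv), THF, −78 °C; then 2, −78 → 0 °C
Reagents that add atoms: none
Why: Alkylation of the lithium amide enolate (SN2 at the C–Br end of 2) should give 3; one equivalent of base at low temperature limits a second deprotonation and cyclopropane closure, and the racemic C2 centre does not matter because it becomes sp2 in step 2.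

Step 2
Reactants: 3 4-chloro-2-methyl-1-(pyrrolidin-1-yl)butan-1-one; 4 propyne
Product: 7 4-(2-chloroethyl)-3,4-dimethylcyclobut-2-en-1-one (racemic), via keteniminium triflate 5 (not isolated), via cyclobuteniminium triflate 6 (not isolated)
Conditions: Tf2O (1.2 equiv), 2,4,6-collidine (1.3 equiv), 4 (5 equiv), ClCH2CH2Cl, −20 → 70 °C (sealed tube); then aq. NaHCO3, 25 °C
Reagents that add atoms: water, O
Why: Keteniminium [2+2] cycloaddition: O-triflation and α-deprotonation of the amide give 5, whose central carbon should bond to the terminal carbon of propyne while its α-carbon closes on the internal carbon, so that hydrolysis of 6 gives the 3-methyl-4,4-disubstituted cyclobutenone 7 (C4 racemic, erased later).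

Step 3
Reactants: 7 4-(2-chloroethyl)-3,4-dimethylcyclobut-2-en-1-one; 8 1-(trimethylsilyl)propyne
Product: 9 4-(2-chloroethyl)-3,4,5-trimethyl-2-(trimethylsilyl)cyclohexa-2,5-dien-1-one (racemic)
Conditions: Ni(cod)2 (10 mol %), PPh3 (20 mol %), toluene, 0 → 40 °C
Reagents that add atoms: none
Why: Proposed new method: Ni(0) should add oxidatively to the strained acyl–C4 σ-bond of 7 (the only C(O)–C(sp3) bond of the four-membered ring; equivalent to a nickel-bound vinylketene), the alkyne should insert into the Ni–C4 bond so that C4 bonds to the methyl-bearing alkyne carbon, and C(acyl)–C(vinyl) reductive elimination should release 9 and Ni(0). The closest known reaction type is the Ni(0)-catalysed annulation of cyclobutenones with alkynes to phenols (and the Ni-catalysed alkyne insertion into cyclobutanones); new here is a fully substituted C4, which must take part in C(sp3)–C(sp2) bond formation and, having no hydrogen, stops the product at the cross-conjugated dienone instead of a phenol. The six-membered ring is closed as a formal [4+2] (C1, C6, C5 and C4 of 7 plus the two alkyne carbons) by reductive elimination from a seven-membered nickelacycle. C4 is the only new stereocentre (the two arms differ by SiMe3); it forms racemic without control, which is harmless because step 4 makes the arms identical. The step needs one orientation of the alkyne (CH3 next to C4, SiMe3 next to C=O), expected because the bulky silyl group avoids the quaternary carbon and ends on the nickel-bound carbon, as the larger alkyne substituent does in the phenol-forming annulations, and because silylalkynes are slow to cyclotrimerise; the primary C–Cl bond should be inert to Ni(0)–phosphine at or below 40 °C.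

Step 4
Reactants: 9 4-(2-chloroethyl)-3,4,5-trimethyl-2-(trimethylsilyl)cyclohexa-2,5-dien-1-one
Product: 10 4-(2-chloroethyl)-3,4,5-trimethylcyclohexa-2,5-dien-1-one
Conditions: Bu4NF (1.1 equiv), AcOH (1.2 equiv), THF, 0 °C
Reagents that add atoms: none
Why: Fluoride-induced protodesilylation of the α-silyl enone (buffered, so that the dienone meets neither strong acid nor strong base) should make the two arms identical and give the achiral dienone 10 with C4 as a prochiral centre.

Step 5
Reactants: 10 4-(2-chloroethyl)-3,4,5-trimethylcyclohexa-2,5-dien-1-one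
Product: 12 (4R,5R)-4-(2-chloroethyl)-3,4,5-trimethylcyclohex-2-en-1-one, via silyl dienol ether 11 (not isolated)
Conditions: Cu(OAc)2·H2O (3 mol %), DTBM-SEGPHOS (3.3 mol %, enantiomer per the assumption), (EtO)2MeSiH (1.5 equiv), toluene, −10 → 25 °C; then 1 M HCl, THF, 0 °C
Reagents that add atoms: none
Why: Cu–H-catalysed asymmetric conjugate reduction used as a desymmetrisation: the chiral copper hydride should reduce only one of the two enantiotopic enone arms and deliver hydride to C5 on the face of the small C4 methyl group (anti to the 2-chloroethyl arm), which would set C5 as R and make C4 the R stereocentre, while trapping as the silyl dienol ether 11 protects the second arm until the acidic work-up.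

Step 6
Reactants: 12 (4R,5R)-4-(2-chloroethyl)-3,4,5-trimethylcyclohex-2-en-1-one
Product: 13 (4R,5R)-4-(2-iodoethyl)-3,4,5-trimethylcyclohex-2-en-1-one
Conditions: NaI (5 equiv), butan-2-one, 80 °C
Reagents that add atoms: sodium iodide, [Na+].[I-]
Why: Finkelstein halide exchange (SN2 at the unhindered primary carbon, driven by precipitation of NaCl) should give the iodide needed for zinc insertion without touching the enone or the stereocentres.

Step 7
Reactants: 14 pent-3-yn-1-ol
Product: 15 pent-3-yn-1-yl 4-methylbenzenesulfonate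
Conditions: TsCl, Et3N, DMAP (cat.), CH2Cl2, 0 °C
Reagents that add atoms: 4-toluenesulfonyl chloride, Cc1ccc(cc1)S(Cl)(=O)=O
Why: Sulfonylation of the primary alcohol turns it into a leaving group for the next C–C bond formation.

Step 8
Reactants: 15 pent-3-yn-1-yl 4-methylbenzenesulfonate; 16 lithium acetylide–ethylenediamine complex
Product: 17 hepta-1,5-diyne
Conditions: DMSO, 15 → 25 °C
Reagents that add atoms: none
Why: SN2 alkynylation of the primary tosylate by lithium acetylide should give the diyne with one terminal and one internal triple bond.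

Step 9
Reactants: 17 hepta-1,5-diyne; 18 oxirane
Product: 21 (3E)-4-methylnon-3-en-7-yn-1-ol, via alkenylalane 19 (not isolated), via lithium alanate 20 (not isolated)
Conditions: Me3Al (2 equiv), Cp2ZrCl2 (0.2 equiv), CH2Cl2, 0 → 25 °C; then n-BuLi, hexane/THF, −78 °C; then 18, −30 → 0 °C
Reagents that add atoms: trimethylaluminium, C[Al](C)C
Why: Zr-catalysed carboalumination (syn methylalumination, much faster at the terminal than at the internal alkyne, methyl to the internal carbon) followed by opening of oxirane by the alanate with retention at the alkenyl carbon should give the trisubstituted (E)-alkene.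

Step 10
Reactants: 21 (3E)-4-methylnon-3-en-7-yn-1-ol
Product: 22 (6E)-9-iodo-6-methylnon-6-en-2-yne
Conditions: I2, PPh3, imidazole, CH2Cl2, 0 °C
Reagents that add atoms: iodine, II
Why: Appel-type iodination should convert the primary alcohol into the iodide under neutral conditions that leave alkene and alkyne untouched.

Step 11
Reactants: 22 (6E)-9-iodo-6-methylnon-6-en-2-yne; 23 4-bromofuran-2(5H)-one
Product: 25 4-[(3E)-4-methylnon-3-en-7-yn-1-yl]furan-2(5H)-one, via alkylzinc iodide 24 (not isolated)
Conditions: Zn dust, LiCl, THF, 40 °C; then 23, Pd(PPh3)4 (5 mol %), THF, 25 °C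
Reagents that add atoms: none
Why: Zinc insertion into the primary iodide and Pd-catalysed Negishi coupling of 24 with the vinylogous acyl bromide 23 should attach the butenolide at its β-carbon, the alkylzinc iodide being inert to lactone and internal alkyne.

Step 12
Reactants: 25 4-[(3E)-4-methylnon-3-en-7-yn-1-yl]furan-2(5H)-one
Product: 27 4-[(3E,7E)-8-iodo-4-methylnona-3,7-dien-1-yl]furan-2(5H)-one, via alkenylzirconocene chloride 26 (not isolated)
Conditions: Cp2Zr(H)Cl (1.5 equiv), THF, 25 → 45 °C; then I2, 0 °C
Reagents that add atoms: iodine, II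
Why: Hydrozirconation (syn addition; with a slight excess of hydride the zirconium settles on the less hindered methyl-bearing carbon) and iodinolysis with retention should give the (E)-2-iodoalkene, the alkyne reacting much faster than the trisubstituted alkene or the lactone.

Step 13
Reactants: 13 (4R,5R)-4-(2-iodoethyl)-3,4,5-trimethylcyclohex-2-en-1-one; 27 4-[(3E,7E)-8-iodo-4-methylnona-3,7-dien-1-yl]furan-2(5H)-one
Product: 29 cyclolinteinone, via alkylzinc iodide 28 (not isolated)
Conditions: 13, Zn dust, LiCl, THF, 40 °C; then 27, Pd(OAc)2 (3 mol %), SPhos (6 mol %), THF/NMP, 25 → 45 °C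
Reagents that add atoms: none
Why: Negishi sp3–sp2 cross-coupling: zinc should insert into the primary C–I bond without affecting the enone, and Pd-catalysed coupling with the alkenyl iodide proceeds with retention of the (E) geometry, which completes the skeleton without touching C4 or C5.

**Compound list**

1 | 1-(pyrrolidin-1-yl)propan-1-one | CCC(=O)N1CCCC1 | starting material
2 | 1-bromo-2-chloroethane | ClCCBr | starting material
3 | 4-chloro-2-methyl-1-(pyrrolidin-1-yl)butan-1-one (racemic) | CC(CCCl)C(=O)N1CCCC1 | intermediate
4 | propyne | CC#C | starting material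
5 | keteniminium triflate, 1-(4-chloro-2-methylbut-1-en-1-ylidene)pyrrolidin-1-ium trifluoromethanesulfonate | CC(CCCl)=C=[N+]1CCCC1.[O-]S(=O)(=O)C(F)(F)F | intermediate
6 | cyclobuteniminium triflate, 1-[4-(2-chloroethyl)-3,4-dimethylcyclobut-2-en-1-ylidene]pyrrolidin-1-ium trifluoromethanesulfonate | CC1=CC(=[N+]2CCCC2)C1(C)CCCl.[O-]S(=O)(=O)C(F)(F)F | intermediate
7 | 4-(2-chloroethyl)-3,4-dimethylcyclobut-2-en-1-one (racemic) | CC1=CC(=O)C1(C)CCCl | intermediate
8 | 1-(trimethylsilyl)propyne | CC#C[Si](C)(C)C | starting material
9 | 4-(2-chloroethyl)-3,4,5-trimethyl-2-(trimethylsilyl)cyclohexa-2,5-dien-1-one (racemic at C4) | CC1=C([Si](C)(C)C)C(=O)C=C(C)C1(C)CCCl | intermediate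
10 | 4-(2-chloroethyl)-3,4,5-trimethylcyclohexa-2,5-dien-1-one (achiral) | CC1=CC(=O)C=C(C)C1(C)CCCl | intermediate
11 | silyl dienol ether of 12, O-[diethoxy(methyl)silyl] on C1, double bonds C1=C6 and C2=C3, C4 and C5 as in 12 | CC1=CC(O[Si](C)(OCC)OCC)=C[C@@H](C)[C@@]1(C)CCCl | intermediate
12 | (4R,5R)-4-(2-chloroethyl)-3,4,5-trimethylcyclohex-2-en-1-one | CC1=CC(=O)C[C@@H](C)[C@@]1(C)CCCl | intermediate
13 | (4R,5R)-4-(2-iodoethyl)-3,4,5-trimethylcyclohex-2-en-1-one | CC1=CC(=O)C[C@@H](C)[C@@]1(C)CCI | intermediate
14 | pent-3-yn-1-ol | CC#CCCO | starting material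
15 | pent-3-yn-1-yl 4-methylbenzenesulfonate | CC#CCCOS(=O)(=O)c1ccc(C)cc1 | intermediate
16 | lithium acetylide–ethylenediamine complex | [Li+].[C-]#C.NCCN | starting material
17 | hepta-1,5-diyne | CC#CCCC#C | intermediate
18 | oxirane | C1CO1 | starting material
19 | alkenylalane, dimethyl[(1E)-2-methylhept-1-en-5-yn-1-yl]alane | CC#CCC/C(C)=C/[Al](C)C | intermediate
20 | lithium alanate, lithium butyl(dimethyl)[(1E)-2-methylhept-1-en-5-yn-1-yl]aluminate | CC#CCC/C(C)=C/[Al-](C)(C)CCCC.[Li+] | intermediate
21 | (3E)-4-methylnon-3-en-7-yn-1-ol | CC#CCC/C(C)=C/CCO | intermediate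
22 | (6E)-9-iodo-6-methylnon-6-en-2-yne | CC#CCC/C(C)=C/CCI | intermediate
23 | 4-bromofuran-2(5H)-one | BrC1=CC(=O)OC1 | starting material
24 | alkylzinc iodide, [(3E)-4-methylnon-3-en-7-yn-1-yl]zinc iodide | CC#CCC/C(C)=C/CC[Zn]I | intermediate
25 | 4-[(3E)-4-methylnon-3-en-7-yn-1-yl]furan-2(5H)-one | CC#CCC/C(C)=C/CCC1=CC(=O)OC1 | intermediate
26 | alkenylzirconocene chloride (Zr on the CH3-bearing alkene carbon, trans to the chain) | C/C(=C\CC/C(C)=C/CCC1=CC(=O)OC1)[Zr](Cl)(C1C=CC=C1)C1C=CC=C1 | intermediate
27 | 4-[(3E,7E)-8-iodo-4-methylnona-3,7-dien-1-yl]furan-2(5H)-one | C/C(I)=C\CC/C(C)=C/CCC1=CC(=O)OC1 | intermediate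
28 | alkylzinc iodide, {2-[(1R,6R)-1,2,6-trimethyl-4-oxocyclohex-2-en-1-yl]ethyl}zinc iodide | CC1=CC(=O)C[C@@H](C)[C@@]1(C)CC[Zn]I | intermediate
29 | cyclolinteinone, 4-{(3E,7E)-4,8-dimethyl-10-[(1R,6R)-1,2,6-trimethyl-4-oxocyclohex-2-en-1-yl]deca-3,7-dien-1-yl}furan-2(5H)-one | CC1=CC(=O)C[C@@H](C)[C@@]1(C)CC/C(C)=C/CC/C(C)=C/CCC1=CC(=O)OC1 | target

**Step count and risks**

Total steps: 13. Longest linear sequence: 7 steps (steps 1–6 and 13; the chain branch, steps 7–12 and 13, is equally long).

Steps most likely to fail:

1. Step 3 (proposed new method). After oxidative addition the nickel-bound vinylketene may decarbonylate or dimerise instead of taking up the alkyne, the alkyne may insert in the opposite orientation, or reductive elimination at the fully substituted carbon may be too slow. The fallback reaches 10 by enolate alkylation and carbonyl transposition, all known chemistry, and sets out from 2. Commercial 5-methylcyclohexane-1,3-dione is converted with ethanol and TsOH (toluene, removal of water) into 3-ethoxy-5-methylcyclohex-2-en-1-one F1. Stork–Danheiser alkylation (LDA, THF, −78 °C, MeI) gives 3-ethoxy-5,6-dimethylcyclohex-2-en-1-one F2. A second deprotonation followed by 2 (DMPU, −78 → 0 °C) builds the quaternary carbon of 6-(2-chloroethyl)-3-ethoxy-5,6-dimethylcyclohex-2-en-1-one F3. Methyl goes in first so that no enolate carrying a 2-chloroethyl group, which would close to a cyclopropane, is formed. MeLi adds to the carbonyl group to give 6-(2-chloroethyl)-3-ethoxy-1,5,6-trimethylcyclohex-2-en-1-ol F4 (not isolated). Aqueous HCl then brings about hydrolysis with allylic transposition to 4-(2-chloroethyl)-3,4,5-trimethylcyclohex-2-en-1-one F5 (racemic, either relative configuration). Dehydrogenation of the C5–C6 bond (IBX, DMSO, 70 °C) removes the C5 stereocentre and gives 10, where the route is rejoined.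

2. Step 5. Within the selected arm the two faces differ only by methyl versus 2-chloroethyl at C4, so facial discrimination may be poor and the C4/C5 relative configuration eroded. Hydride transfer to a β-carbon next to a quaternary centre may also be slow. The fallback sets out from 10 and returns at 12. It replaces the metal hydride by a biocatalytic C=C reduction with an ene-reductase of the Old Yellow Enzyme family (NADP+, glucose dehydrogenase, glucose, phosphate buffer pH 7 with 5% DMSO, 30 °C). This is a known way to desymmetrise 4,4-disubstituted cyclohexa-2,5-dienones. The dienone must lie flat on the flavin, so only the face whose C4 substituent is the methyl group can be presented to N5–H; the face is thus fixed by a different principle than ligand bulk. The arm is chosen by the active site, and a panel of stereocomplementary enzymes is to be screened for the (4R,5R) product. No new compound is made on this way (entry F0).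

3. Step 12. The zirconium hydride may partly reduce the butenolide, and regiochemical equilibration of the alkenylzirconium may be incomplete. The fallback changes the order of events so that the hydride never meets the lactone; it sets out from 21 and returns at 29. Silylation (TBSCl, imidazole, DMF) gives tert-butyl(dimethyl){[(3E)-4-methylnon-3-en-7-yn-1-yl]oxy}silane F6. Hydrozirconation (Cp2Zr(H)Cl, THF) gives the alkenylzirconocene chloride F7 (not isolated), and iodinolysis gives tert-butyl{[(3E,7E)-8-iodo-4-methylnona-3,7-dien-1-yl]oxy}dimethylsilane F8. Negishi coupling of F8 with zinc reagent 28 (Pd(OAc)2, SPhos) gives (4R,5R)-4-[(3E,7E)-10-{[tert-butyl(dimethyl)silyl]oxy}-3,7-dimethyldeca-3,7-dien-1-yl]-3,4,5-trimethylcyclohex-2-en-1-one F9. Bu4NF gives (4R,5R)-4-[(3E,7E)-10-hydroxy-3,7-dimethyldeca-3,7-dien-1-yl]-3,4,5-trimethylcyclohex-2-en-1-one F10, and I2/PPh3/imidazole gives (4R,5R)-4-[(3E,7E)-10-iodo-3,7-dimethyldeca-3,7-dien-1-yl]-3,4,5-trimethylcyclohex-2-en-1-one F11. Zinc insertion gives the alkylzinc iodide F12 (not isolated), and Pd-catalysed coupling with 23 gives 29.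

**Further compounds**

F1 | step 3 | 3-ethoxy-5-methylcyclohex-2-en-1-one | CCOC1=CC(=O)CC(C)C1
F2 | step 3 | 3-ethoxy-5,6-dimethylcyclohex-2-en-1-one | CCOC1=CC(=O)C(C)C(C)C1
F3 | step 3 | 6-(2-chloroethyl)-3-ethoxy-5,6-dimethylcyclohex-2-en-1-one | CCOC1=CC(=O)C(C)(CCCl)C(C)C1
F4 | step 3 | 6-(2-chloroethyl)-3-ethoxy-1,5,6-trimethylcyclohex-2-en-1-ol | CCOC1=CC(C)(O)C(C)(CCCl)C(C)C1
F5 | step 3 | 4-(2-chloroethyl)-3,4,5-trimethylcyclohex-2-en-1-one (racemic, diastereomer mixture) | CC1=CC(=O)CC(C)C1(C)CCCl
F0 | step 5 | none | none
F6 | step 12 | tert-butyl(dimethyl){[(3E)-4-methylnon-3-en-7-yn-1-yl]oxy}silane | CC#CCC/C(C)=C/CCO[Si](C)(C)C(C)(C)C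
F7 | step 12 | alkenylzirconocene chloride of F6 (Zr on the CH3-bearing alkene carbon) | C/C(=C\CC/C(C)=C/CCO[Si](C)(C)C(C)(C)C)[Zr](Cl)(C1C=CC=C1)C1C=CC=C1
F8 | step 12 | tert-butyl{[(3E,7E)-8-iodo-4-methylnona-3,7-dien-1-yl]oxy}dimethylsilane | C/C(I)=C\CC/C(C)=C/CCO[Si](C)(C)C(C)(C)C
F9 | step 12 | (4R,5R)-4-[(3E,7E)-10-{[tert-butyl(dimethyl)silyl]oxy}-3,7-dimethyldeca-3,7-dien-1-yl]-3,4,5-trimethylcyclohex-2-en-1-one | CC1=CC(=O)C[C@@H](C)[C@@]1(C)CC/C(C)=C/CC/C(C)=C/CCO[Si](C)(C)C(C)(C)C
F10 | step 12 | (4R,5R)-4-[(3E,7E)-10-hydroxy-3,7-dimethyldeca-3,7-dien-1-yl]-3,4,5-trimethylcyclohex-2-en-1-one | CC1=CC(=O)C[C@@H](C)[C@@]1(C)CC/C(C)=C/CC/C(C)=C/CCO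
F11 | step 12 | (4R,5R)-4-[(3E,7E)-10-iodo-3,7-dimethyldeca-3,7-dien-1-yl]-3,4,5-trimethylcyclohex-2-en-1-one | CC1=CC(=O)C[C@@H](C)[C@@]1(C)CC/C(C)=C/CC/C(C)=C/CCI
F12 | step 12 | alkylzinc iodide from F11 | CC1=CC(=O)C[C@@H](C)[C@@]1(C)CC/C(C)=C/CC/C(C)=C/CC[Zn]I
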